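**Retrosynthetic overview**
1. The pyran ring is closed last: O1–C8a by intramolecular oxa-Michael addition of the tertiary alcohol to a p-quinone monoketal, then loss of MeOH, which rearomatizes directly to the 5-OH/6,8-OMe pattern; C4–C4a by Sonogashira coupling and Z-semi-hydrogenation.
2. Key disconnection: the central CH2–CH2 bond, made by radical conjugate addition of a β-silyloxy primary alkyl radical (carrying the future chromene C2, taken from a chiral epoxy alcohol) to an exocyclic enone. The regiodefined enolate formed in that step is C-methylated to set the quaternary ring carbon.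
3. Exocyclic methylene by Peterson olefination; ring CH(CH3) centre by ene-reductase reduction of a cyclohexenone.
4. Ring order: cyclohexane ring bought intact; benzene ring from a simple dihydroxybenzene (carried as an iodo quinone monoketal, rearomatized at the end); pyran ring last.

Assumption: (R)-2-methylglycidol of high ee is taken as a purchasable building block.

**Route**

Step 1
Reactants: 1 2-methylcyclohex-2-en-1-one
Product: 2 (2R)-2-methylcyclohexan-1-one
Conditions: ene-reductase OYE2, NADP+ (cat.), glucose dehydrogenase, D-glucose, phosphate buffer pH 7, 30 °C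
Reagents that add atoms: none
Why: Old-yellow-enzyme ene-reductases reduce 2-alkylcyclohex-2-enones by trans addition of hydride (C3) and a proton (C2) (biocatalytic asymmetric conjugate reduction), which sets the (R) centre at C2 in high ee at neutral pH where it does not racemize.

Step 2
Reactants: 2 (2R)-2-methylcyclohexan-1-one
Product: 5 (2R)-2-methyl-6-methylidenecyclohexan-1-one, via Mannich base 3 (not isolated), via methiodide 4 (not isolated)
Conditions: LiN(i-Pr)2, THF, −78 °C; CH2=NMe2+ I−, −78 °C to rt; MeI; aq. NaHCO3, CH2Cl2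
Reagents that add atoms: N,N-dimethylmethyleneiminium iodide (Eschenmoser's salt), C=[N+](C)C.[I-]
Why: Kinetic deprotonation on the CH2 side, Mannich reaction, N-methylation and base-induced β-elimination of Me3N (Eschenmoser methylenation) give the exocyclic enone without touching the existing stereocentre; it is used at once because α-methylene ketones dimerize.

Step 3
Reactants: 6 [(2R)-2-methyloxiran-2-yl]methanol ((R)-2-methylglycidol)
Product: 8 (2R)-2-ethynyl-2-methyloxirane, via epoxy aldehyde 7 (not isolated)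
Conditions: TEMPO (cat.), PhI(OAc)2, CH2Cl2, rt; then dimethyl (1-diazo-2-oxopropyl)phosphonate, K2CO3, MeOH, 0 °C to rt
Reagents that add atoms: dimethyl (1-diazo-2-oxopropyl)phosphonate (Ohira–Bestmann reagent), CC(=O)C(=[N+]=[N-])P(=O)(OC)OC
Why: Nitroxyl-catalysed oxidation gives the non-enolizable epoxy aldehyde, which is homologated in the same flask by Ohira–Bestmann (Seyferth–Gilbert) alkynylation; the quaternary epoxide carbon is not involved, so its configuration is kept.

Step 4
Reactants: 8 (2R)-2-ethynyl-2-methyloxirane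
Product: 9 {[(2R)-1-iodo-2-methylbut-3-yn-2-yl]oxy}trimethylsilane
Conditions: Me3SiI, CH2Cl2, −78 °C
Reagents that add atoms: iodotrimethylsilane, C[Si](C)(C)I
Why: Me3SiI opens 2,2-disubstituted epoxides by SN2 attack of iodide at the CH2 terminus with O-silylation, so the tertiary C–O bond and its configuration are retained.

Step 5
Reactants: 9 {[(2R)-1-iodo-2-methylbut-3-yn-2-yl]oxy}trimethylsilane; 5 (2R)-2-methyl-6-methylidenecyclohexan-1-one
Product: 11 (2R,6R)-2,6-dimethyl-2-[(3S)-3-methyl-3-(trimethylsilyloxy)pent-4-yn-1-yl]cyclohexan-1-one, via boron enolate 10 (not isolated)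
Conditions: Et3B, air, toluene, −20 °C (5 added over 4 h); then THF, MeLi (1 equiv per boron), −78 °C; MeI, DMPU, −78 to −20 °C
Reagents that add atoms: iodomethane, CI
Why: Proposed new method: ethyl radicals from Et3B/O2 abstract iodine from 9, the β-silyloxy primary radical (1,2-alkynyl shift is slow) adds to the unhindered exocyclic CH2 of 5 (Giese-type radical conjugate addition), the enoxyl radical displaces ethyl from Et3B to give regiodefined boron enolate 10, and its lithium ate complex is C-methylated by MeI on the face anti to the pseudoaxial methyl of the neighbouring stereocentre, so the quaternary carbon forms with the two ring methyls trans; closest known reactions are the trialkylborane-mediated radical 1,4-addition to α-methylene ketones giving boron enolates (Brown, Oshima–Utimoto) and the alkylation of enoxyborates (Hooz, Negishi).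

Step 6
Reactants: 11 (2R,6R)-2,6-dimethyl-2-[(3S)-3-methyl-3-(trimethylsilyloxy)pent-4-yn-1-yl]cyclohexan-1-one
Product: 13 (3S)-5-[(1R,3R)-1,3-dimethyl-2-methylidenecyclohexyl]-3-methylpent-1-yn-3-ol, via Peterson carbinol 12 (not isolated)
Conditions: Me3SiCH2Li (3 equiv), CeCl3, THF, −78 to 0 °C; then aq. HF, MeCN, rt
Reagents that add atoms: (trimethylsilyl)methyllithium, [Li]C[Si](C)(C)C
Why: Peterson olefination: the weakly basic organocerium reagent adds to the hindered, enolizable ketone without epimerizing the adjacent CH(CH3) centre, and HF then eliminates Me3Si/OH to the exocyclic alkene and frees the tertiary alcohol; no stereocentre is created or touched.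

Step 7
Reactants: 14 benzene-1,3-diol (resorcinol)
Product: 15 1,3-dimethoxybenzene
Conditions: Me2SO4, K2CO3, acetone, reflux
Reagents that add atoms: dimethyl sulfate, COS(=O)(=O)OC
Why: Williamson O-methylation of both phenols.

Step 8
Reactants: 15 1,3-dimethoxybenzene
Product: 16 2,4-dimethoxybenzaldehyde
Conditions: POCl3, DMF, 0 to 60 °C; then H2O
Reagents that add atoms: N,N-dimethylformamide, CN(C)C=O; water, O
Why: Vilsmeier–Haack formylation occurs at C4, para to one methoxy group and ortho to the other, the only doubly activated unhindered position.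

Step 9
Reactants: 16 2,4-dimethoxybenzaldehyde
Product: 18 2,4-dimethoxyphenol, via aryl formate 17 (not isolated)
Conditions: mCPBA, CH2Cl2, rt; then K2CO3 (cat.), MeOH
Reagents that add atoms: 3-chloroperoxybenzoic acid, OOC(=O)c1cccc(Cl)c1
Why: Dakin-type Baeyer–Villiger oxidation of the electron-rich aldehyde proceeds with aryl migration to the formate, which is methanolysed to the phenol.

Step 10
Reactants: 18 2,4-dimethoxyphenol
Product: 19 2,4,4-trimethoxycyclohexa-2,5-dien-1-one
Conditions: PhI(OAc)2, MeOH, 0 °C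
Reagents that add atoms: methanol, CO
Why: Oxidative dearomatization of a p-methoxyphenol with PhI(OAc)2 in methanol traps the phenoxenium ion at the para carbon to give the p-quinone monoketal.

Step 11
Reactants: 19 2,4,4-trimethoxycyclohexa-2,5-dien-1-one
Product: 20 6-iodo-2,4,4-trimethoxycyclohexa-2,5-dien-1-one
Conditions: I2, pyridine, CH2Cl2, rt
Reagents that add atoms: iodine, II
Why: Johnson α-iodination (conjugate addition of pyridine, iodination, elimination) takes place at the only enone α-carbon that carries hydrogen.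

Step 12
Reactants: 13 (3S)-5-[(1R,3R)-1,3-dimethyl-2-methylidenecyclohexyl]-3-methylpent-1-yn-3-ol; 20 6-iodo-2,4,4-trimethoxycyclohexa-2,5-dien-1-one
Product: 21 6-{(3S)-5-[(1R,3R)-1,3-dimethyl-2-methylidenecyclohexyl]-3-hydroxy-3-methylpent-1-yn-1-yl}-2,4,4-trimethoxycyclohexa-2,5-dien-1-one
Conditions: PdCl2(PPh3)2 (5 mol %), CuI (10 mol %), i-Pr2NEt, THF, 0 °C to rt
Reagents that add atoms: none
Why: Sonogashira coupling: α-iodoenones undergo fast oxidative addition and couple with terminal alkynes at or below room temperature, leaving the ketal, the tertiary alcohol and the hindered exocyclic alkene untouched; no stereocentre is affected.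

Step 13
Reactants: 21 6-{(3S)-5-[(1R,3R)-1,3-dimethyl-2-methylidenecyclohexyl]-3-hydroxy-3-methylpent-1-yn-1-yl}-2,4,4-trimethoxycyclohexa-2,5-dien-1-one
Product: 24 (2S)-2-{2-[(1R,3R)-1,3-dimethyl-2-methylidenecyclohexyl]ethyl}-6,8-dimethoxy-2-methyl-2H-chromen-5-ol (metachromin B), via Z-alkenyl dienone 22 (not isolated), via bicyclic enol ketal 23 (not isolated)
Conditions: H2 (1 atm), Pd/CaCO3 poisoned with Pb(OAc)2, quinoline, EtOAc, 0 °C; filter; pyridinium p-toluenesulfonate (10 mol %), 4 Å sieves, CH2Cl2, rt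
Reagents that add atoms: none
Why: Proposed new method: Lindlar semi-hydrogenation gives the Z-alkene 22, which holds the tertiary hydroxyl next to the β-carbon of the cross-conjugated dienone so that 6-endo oxa-Michael addition gives 23, and acid-induced loss of methanol from the ketal aromatizes the ring to the 5-hydroxy-6,8-dimethoxy pattern without ever breaking the C2–O bond, so the (S) centre is retained; closest known reactions are Z-selective Lindlar hydrogenation and the conjugate addition/aromatization of nucleophiles with p-quinone monoketals.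

**Compound list**
1 | 2-methylcyclohex-2-en-1-one | CC1=CCCCC1=O | starting material
2 | (2R)-2-methylcyclohexan-1-one | O=C1[C@H](C)CCCC1 | intermediate
3 | (6R)-2-[(dimethylamino)methyl]-6-methylcyclohexan-1-one (C2 epimers) | O=C1[C@H](C)CCCC1CN(C)C | intermediate
4 | trimethyl{[(3R)-3-methyl-2-oxocyclohexyl]methyl}ammonium iodide | O=C1[C@H](C)CCCC1C[N+](C)(C)C.[I-] | intermediate
5 | (2R)-2-methyl-6-methylidenecyclohexan-1-one | O=C1[C@H](C)CCCC1=C | intermediate
6 | [(2R)-2-methyloxiran-2-yl]methanol | C[C@@]1(CO)CO1 | starting material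
7 | (2S)-2-methyloxirane-2-carbaldehyde | C[C@@]1(C=O)CO1 | intermediate
8 | (2R)-2-ethynyl-2-methyloxirane | C[C@@]1(C#C)CO1 | intermediate
9 | {[(2R)-1-iodo-2-methylbut-3-yn-2-yl]oxy}trimethylsilane | C[C@@](O[Si](C)(C)C)(C#C)CI | intermediate
10 | diethyl({(6R)-6-methyl-2-[(3S)-3-methyl-3-(trimethylsilyloxy)pent-4-yn-1-yl]cyclohex-1-en-1-yl}oxy)borane | CCB(CC)OC1=C(CC[C@](C)(O[Si](C)(C)C)C#C)CCC[C@H]1C | intermediate
11 | (2R,6R)-2,6-dimethyl-2-[(3S)-3-methyl-3-(trimethylsilyloxy)pent-4-yn-1-yl]cyclohexan-1-one | O=C1[C@H](C)CCC[C@]1(C)CC[C@](C)(O[Si](C)(C)C)C#C | intermediate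
12 | (2R,6R)-2,6-dimethyl-2-[(3S)-3-methyl-3-(trimethylsilyloxy)pent-4-yn-1-yl]-1-[(trimethylsilyl)methyl]cyclohexan-1-ol (C1 epimers) | C[Si](C)(C)CC1(O)[C@H](C)CCC[C@]1(C)CC[C@](C)(O[Si](C)(C)C)C#C | intermediate
13 | (3S)-5-[(1R,3R)-1,3-dimethyl-2-methylidenecyclohexyl]-3-methylpent-1-yn-3-ol | C=C1[C@H](C)CCC[C@]1(C)CC[C@](C)(O)C#C | intermediate
14 | benzene-1,3-diol | Oc1cccc(O)c1 | starting material
15 | 1,3-dimethoxybenzene | COc1cccc(OC)c1 | intermediate
16 | 2,4-dimethoxybenzaldehyde | COc1ccc(C=O)c(OC)c1 | intermediate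
17 | 2,4-dimethoxyphenyl formate | COc1ccc(OC=O)c(OC)c1 | intermediate
18 | 2,4-dimethoxyphenol | COc1ccc(O)c(OC)c1 | intermediate
19 | 2,4,4-trimethoxycyclohexa-2,5-dien-1-one | COC1=CC(OC)(OC)C=CC1=O | intermediate
20 | 6-iodo-2,4,4-trimethoxycyclohexa-2,5-dien-1-one | COC1=CC(OC)(OC)C=C(I)C1=O | intermediate
21 | 6-{(3S)-5-[(1R,3R)-1,3-dimethyl-2-methylidenecyclohexyl]-3-hydroxy-3-methylpent-1-yn-1-yl}-2,4,4-trimethoxycyclohexa-2,5-dien-1-one | COC1=CC(OC)(OC)C=C(C#C[C@@](C)(O)CC[C@@]2(C)CCC[C@@H](C)C2=C)C1=O | intermediate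
22 | 6-{(1Z,3S)-5-[(1R,3R)-1,3-dimethyl-2-methylidenecyclohexyl]-3-hydroxy-3-methylpent-1-en-1-yl}-2,4,4-trimethoxycyclohexa-2,5-dien-1-one | COC1=CC(OC)(OC)C=C(/C=C\[C@@](C)(O)CC[C@@]2(C)CCC[C@@H](C)C2=C)C1=O | intermediate
23 | (2S)-2-{2-[(1R,3R)-1,3-dimethyl-2-methylidenecyclohexyl]ethyl}-6,8,8-trimethoxy-2-methyl-8,8a-dihydro-2H-chromen-5-ol (C8a epimers) | C=C1[C@H](C)CCC[C@]1(C)CC[C@@]1(C)C=CC2=C(O)C(OC)=CC(OC)(OC)C2O1 | intermediate
24 | (2S)-2-{2-[(1R,3R)-1,3-dimethyl-2-methylidenecyclohexyl]ethyl}-6,8-dimethoxy-2-methyl-2H-chromen-5-ol (metachromin B) | C=C1[C@H](C)CCC[C@]1(C)CC[C@@]1(C)C=Cc2c(O)c(OC)cc(OC)c2O1 | target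

**Totals**
Total steps: 13. Longest linear sequence: 7 (steps 7–13).

**Steps most likely to fail, with fallbacks**

Step 5 (radical union and enolate methylation). Ethyl radicals can add to the enone in competition with iodine transfer from a primary iodide, the propargylic radical may rearrange, and the alkyne C–H is exposed to MeLi. The fallback sets out from 6 (with 5) and comes back at 13; it keeps the radical union but installs the alkyne afterwards. Compound 6 is O-silylated (Me3SiCl, Et3N) and opened with Me3SiI to (2R)-1-iodo-2-methyl-2,3-bis(trimethylsilyloxy)propane F1, whose radical has no unsaturation and no acidic C–H. The same Et3B/air addition to 5 and MeLi/MeI methylation give (2R,6R)-2,6-dimethyl-2-[(3S)-3-methyl-3,4-bis(trimethylsilyloxy)butyl]cyclohexan-1-one F2. Methylenation with Cp2TiMe2 (toluene, 70 °C, possible because no alkyne is present) gives (1R,3R)-1,3-dimethyl-2-methylidene-1-[(3S)-3-methyl-3,4-bis(trimethylsilyloxy)butyl]cyclohexane F3. Swern oxidation, which cleaves and oxidizes only the primary silyl ether, gives (2S)-4-[(1R,3R)-1,3-dimethyl-2-methylidenecyclohexyl]-2-methyl-2-(trimethylsilyloxy)butanal F4. Ohira–Bestmann alkynylation in K2CO3/MeOH, which also removes the tertiary silyl group, gives 13.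

Step 6 (methylenation of a 2,2,6-trisubstituted, epimerizable ketone). If the bulky silylmethyl carbanion does not add, the fallback sets out from 11 and comes back at 13. The carbanion addition–elimination is replaced by direct carbonyl-to-methylidene exchange with the non-basic titanium–zinc gem-dimetallic reagent (Zn, CH2Br2, TiCl4, THF/CH2Cl2), which tolerates the terminal alkyne and gives {[(3S)-5-[(1R,3R)-1,3-dimethyl-2-methylidenecyclohexyl]-3-methylpent-1-yn-3-yl]oxy}trimethylsilane F5. K2CO3 in MeOH then frees the alcohol to give 13.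

Step 13 (semi-hydrogenation in the presence of the dienone, then ring closure). If hydrogenation attacks the quinone monoketal or over-reduces, the fallback sets out from 13 (with 20) and comes back at 22, avoiding H2 altogether. Rhodium-catalysed trans-hydroboration of 13 ([Rh(cod)Cl]2, P(i-Pr)3, Et3N, pinacolborane) gives (1Z,3S)-5-[(1R,3R)-1,3-dimethyl-2-methylidenecyclohexyl]-3-methyl-1-(4,4,5,5-tetramethyl-1,3,2-dioxaborolan-2-yl)pent-1-en-3-ol F6. Suzuki coupling of this with 20 (Pd(PPh3)4, K3PO4, dioxane) gives the Z-alkenyl dienone 22 directly, and the acid treatment of step 13 then closes and aromatizes it to 24.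

**Further compounds**
F1 | step 5 | (2R)-1-iodo-2-methyl-2,3-bis(trimethylsilyloxy)propane | C[C@@](O[Si](C)(C)C)(CO[Si](C)(C)C)CI
F2 | step 5 | (2R,6R)-2,6-dimethyl-2-[(3S)-3-methyl-3,4-bis(trimethylsilyloxy)butyl]cyclohexan-1-one | O=C1[C@H](C)CCC[C@]1(C)CC[C@](C)(O[Si](C)(C)C)CO[Si](C)(C)C
F3 | step 5 | (1R,3R)-1,3-dimethyl-2-methylidene-1-[(3S)-3-methyl-3,4-bis(trimethylsilyloxy)butyl]cyclohexane | C=C1[C@H](C)CCC[C@]1(C)CC[C@](C)(O[Si](C)(C)C)CO[Si](C)(C)C
F4 | step 5 | (2S)-4-[(1R,3R)-1,3-dimethyl-2-methylidenecyclohexyl]-2-methyl-2-(trimethylsilyloxy)butanal | C=C1[C@H](C)CCC[C@]1(C)CC[C@](C)(O[Si](C)(C)C)C=O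
F5 | step 6 | {[(3S)-5-[(1R,3R)-1,3-dimethyl-2-methylidenecyclohexyl]-3-methylpent-1-yn-3-yl]oxy}trimethylsilane | C=C1[C@H](C)CCC[C@]1(C)CC[C@](C)(O[Si](C)(C)C)C#C
F6 | step 13 | (1Z,3S)-5-[(1R,3R)-1,3-dimethyl-2-methylidenecyclohexyl]-3-methyl-1-(4,4,5,5-tetramethyl-1,3,2-dioxaborolan-2-yl)pent-1-en-3-ol | C=C1[C@H](C)CCC[C@]1(C)CC[C@](C)(O)/C=C\B1OC(C)(C)C(C)(C)O1
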